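## Retrosynthetic overview

1. Locants (clerodane type): ring A = C1–C5 and C10 (cyclohexene carrying the C18/C19 lactone); ring B = C5–C10 (C7–OAc, C8=C17H2, C9–C20H3); ring C = C1, C10, C9, C11, C12(=O) and the furan C3–C2 edge.
2. Endgame from a ring-B enone C7(=O)–C8(CH2OMe)=C9: C20 by conjugate methyl addition, C17 methylene by loss of methanol, C7 reduction and acetylation, C12 carbinol oxidation.
3. Key disconnection: the enone comes from a cyclobutanone (C7, C6, C5, C10) cis-fused to ring A. Rhodium cuts the strained acyl bond C7–C10 and sews in the alkyne C8≡C9, which hangs from C10 through C1, the furan, C12 and C11. The four-membered ring grows by two carbons into ring B while the seven-membered ring C closes.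
4. Enabling feature: C7 is oxygenated, has C8/C9 unsaturation next to it and sits 1,2 to C10 on ring A; C9 is tied to C1 by a flat 2,3-disubstituted furan that stands cis to C7. This is a cyclobutanone with an α-tethered alkyne.
5. Cyclobutanone, ring A and lactone arise together from one intramolecular Diels–Alder reaction of a cyclobutenone dienoate ester. Ring order: furan (bought), four-membered ring, A + lactone, then B + C.

Key step: step 14

Remarks on the chemistry:
- The C12 carbinol centre set in step 3 is only a handle; (R) is assumed from the (R)-configured phosphoric acid. It makes every later intermediate a single diastereomer and is erased in step 20.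
- The sense of induction of the oxazaborolidinium catalyst in step 13 is assumed by analogy with its Diels–Alder reactions of 2-cycloalkenones; the (R)-catalyst is taken to give the antipode drawn.
- "α" is the face of H10; "β" is the opposite face.

## Route

Step 1
Reactants: 1 3-bromofuran-2-carbaldehyde
Product: 2 2-(3-bromofuran-2-yl)-1,3-dioxolane
Conditions: HOCH2CH2OH, p-TsOH (cat.), toluene, reflux, azeotropic removal of water
Reagents that add atoms: ethylene glycol, OCCO
Why: Acid-catalysed acetalisation masks the aldehyde (future C1) during the organolithium steps; no stereocentre is formed.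

Step 2
Reactants: 2 2-(3-bromofuran-2-yl)-1,3-dioxolane
Product: 4 2-(1,3-dioxolan-2-yl)furan-3-carbaldehyde, via 3-lithiofuran acetal 3 (not isolated)
Conditions: n-BuLi, THF, −78 °C; DMF; aq. NH4Cl
Reagents that add atoms: n-butyllithium, [Li]CCCC; N,N-dimethylformamide, CN(C)C=O
Why: Bromine–lithium exchange followed by formylation with DMF installs the aldehyde carbon that becomes C12; no stereocentre is formed.

Step 3
Reactants: 4 2-(1,3-dioxolan-2-yl)furan-3-carbaldehyde; 5 allenylboronic acid pinacol ester
Product: 6 (R)-1-[2-(1,3-dioxolan-2-yl)furan-3-yl]but-3-yn-1-ol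
Conditions: (R)-3,3′-bis(2,4,6-triisopropylphenyl)-1,1′-binaphthyl-2,2′-diyl hydrogen phosphate (10 mol%), 4 Å molecular sieves, toluene, 0 °C
Reagents that add atoms: none
Why: Chiral phosphoric acid-catalysed propargylboration (SE2′ addition of the allenylboronate through a six-membered transition state) should give the homopropargylic alcohol; the catalyst sets C12.

Step 4
Reactants: 6 (R)-1-[2-(1,3-dioxolan-2-yl)furan-3-yl]but-3-yn-1-ol
Product: 7 (R)-tert-butyl{[1-(2-(1,3-dioxolan-2-yl)furan-3-yl)but-3-yn-1-yl]oxy}dimethylsilane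
Conditions: TBSCl, imidazole, DMF, 25 °C
Reagents that add atoms: tert-butyldimethylsilyl chloride, CC(C)(C)[Si](C)(C)Cl
Why: Imidazole-promoted silylation protects the C12 oxygen until step 19.

Step 5
Reactants: 7 (R)-tert-butyl{[1-(2-(1,3-dioxolan-2-yl)furan-3-yl)but-3-yn-1-yl]oxy}dimethylsilane
Product: 9 (R)-tert-butyl{[1-(2-(1,3-dioxolan-2-yl)furan-3-yl)-5-methoxypent-3-yn-1-yl]oxy}dimethylsilane, via lithium acetylide 8 (not isolated)
Conditions: n-BuLi (1.05 equiv), THF, −78 °C; ClCH2OMe, −78 → 0 °C
Reagents that add atoms: n-butyllithium, [Li]CCCC; chloromethyl methyl ether, COCCl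
Why: Deprotonation of the terminal alkyne (far more acidic than any furan C–H) and SN2 alkylation of the acetylide add C17 as a methoxymethyl group, a latent leaving group for step 16.

Step 6
Reactants: 9 (R)-tert-butyl{[1-(2-(1,3-dioxolan-2-yl)furan-3-yl)-5-methoxypent-3-yn-1-yl]oxy}dimethylsilane
Product: 10 3-[(R)-1-(tert-butyldimethylsilyloxy)-5-methoxypent-3-yn-1-yl]furan-2-carbaldehyde
Conditions: PPTS, acetone/H2O (10:1), 50 °C
Reagents that add atoms: water, O
Why: Mild acid hydrolysis of the furfural-type acetal (oxocarbenium ion stabilised by the furan) frees the aldehyde; the silyl ether and the propargylic ether should survive.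

Step 7
Reactants: 10 3-[(R)-1-(tert-butyldimethylsilyloxy)-5-methoxypent-3-yn-1-yl]furan-2-carbaldehyde; 11 triethyl 4-phosphonocrotonate
Product: 12 ethyl (2E,4E)-5-{3-[(R)-1-(tert-butyldimethylsilyloxy)-5-methoxypent-3-yn-1-yl]furan-2-yl}penta-2,4-dienoate
Conditions: LiHMDS, THF, −78 → 0 °C
Reagents that add atoms: none
Why: Vinylogous Horner–Wadsworth–Emmons olefination; the stabilised phosphonate gives the new double bond E and the crotonate keeps its E geometry, so the (2E,4E)-diene should result.

Step 8
Reactants: 12 ethyl (2E,4E)-5-{3-[(R)-1-(tert-butyldimethylsilyloxy)-5-methoxypent-3-yn-1-yl]furan-2-yl}penta-2,4-dienoate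
Product: 13 (2E,4E)-5-{3-[(R)-1-(tert-butyldimethylsilyloxy)-5-methoxypent-3-yn-1-yl]furan-2-yl}penta-2,4-dienoic acid
Conditions: LiOH, THF/MeOH/H2O, 25 °C; 1 M HCl to pH 3
Reagents that add atoms: lithium hydroxide, [Li+].[OH-]
Why: Saponification of the ethyl ester; the secondary silyl ether and the diene tolerate LiOH at room temperature.

Step 9
Reactants: 14 tert-butyldimethyl(prop-2-yn-1-yloxy)silane; 15 trichloroacetyl chloride
Product: 17 3-[(tert-butyldimethylsilyloxy)methyl]-4,4-dichlorocyclobut-2-en-1-one, via dichloroketene 16 (not isolated)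
Conditions: Zn–Cu couple, Et2O/DME, 25 °C
Reagents that add atoms: none
Why: [2+2] cycloaddition of dichloroketene (from zinc dechlorination of the acid chloride) to the terminal alkyne; the ketene carbonyl carbon bonds to the terminal alkyne carbon, so the substituent ends at C3 of the cyclobutenone.

Step 10
Reactants: 17 3-[(tert-butyldimethylsilyloxy)methyl]-4,4-dichlorocyclobut-2-en-1-one
Product: 18 3-[(tert-butyldimethylsilyloxy)methyl]cyclobut-2-en-1-one
Conditions: Zn dust, AcOH, TMEDA, EtOH, 0 °C
Reagents that add atoms: none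
Why: Zinc reduction of the α,α-dichloroketone in amine-buffered acetic acid removes both chlorines without reducing the enone.

Step 11
Reactants: 18 3-[(tert-butyldimethylsilyloxy)methyl]cyclobut-2-en-1-one
Product: 19 3-(hydroxymethyl)cyclobut-2-en-1-one
Conditions: HF·pyridine, THF, 0 °C; used at once
Reagents that add atoms: none
Why: Fluoride cleavage of the primary silyl ether under acidic, non-nucleophilic conditions spares the base-sensitive cyclobutenone.

Step 12
Reactants: 13 (2E,4E)-5-{3-[(R)-1-(tert-butyldimethylsilyloxy)-5-methoxypent-3-yn-1-yl]furan-2-yl}penta-2,4-dienoic acid; 19 3-(hydroxymethyl)cyclobut-2-en-1-one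
Product: 20 (3-oxocyclobut-1-en-1-yl)methyl (2E,4E)-5-{3-[(R)-1-(tert-butyldimethylsilyloxy)-5-methoxypent-3-yn-1-yl]furan-2-yl}penta-2,4-dienoate
Conditions: EDC·HCl, DMAP (10 mol%), CH2Cl2, 0 °C
Reagents that add atoms: none
Why: Carbodiimide (Steglich) esterification joins the two fragments under near-neutral conditions at 0 °C, where background cycloaddition should be slow.

Step 13
Reactants: 20 (3-oxocyclobut-1-en-1-yl)methyl (2E,4E)-5-{3-[(R)-1-(tert-butyldimethylsilyloxy)-5-methoxypent-3-yn-1-yl]furan-2-yl}penta-2,4-dienoate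
Product: 21 Diels–Alder adduct: cyclobutanone (C7=O, C6H2, C5, C10) cis-fused to cyclohexene ring A (C2=C3); γ-lactone C18(=O)–O–C19H2 trans-fused at C4–C5; furan at C1 cis to C7; H1, H4, H10 and C19 on the α face; furan C3 carries the (R)-CH(OTBS)CH2C≡CCH2OMe chain
Conditions: (R)-3,3-diphenyl-1-(2-methylphenyl)tetrahydro-1H,3H-pyrrolo[1,2-c][1,3,2]oxazaborole activated with HNTf2 (20 mol%), CH2Cl2, −40 → −10 °C
Reagents that add atoms: none
Why: Type 1 intramolecular Diels–Alder reaction of a strain-activated cyclobutenone with the (E,E)-diene under chiral oxazaborolidinium catalysis: the cis dienophile fixes the cis fusion C5/C10, the endo ketone (which forces the three-atom ester tether exo) puts the furan at C1 cis to C7 and gives the trans lactone, and the catalyst on the ketone selects the diene face; because C12 is already a stereocentre, the minor facial isomer is a separable diastereomer.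

Step 14
Reactants: 21 Diels–Alder adduct (cis-fused cyclobutanone with the alkyne tether)
Product: 22 tetracyclic enone: ring B = cyclohex-2-enone C7(=O)–C8(CH2OMe)=C9 with C6H2, C5, C10; ring C closed (C9–C11H2–C12H(OTBS)–furan–C1–C10); ring A (C2=C3) and trans-lactone unchanged; H1, H4, H10 and C19 α; C12 (R)
Conditions: [Rh(C2H4)2Cl]2 (5 mol%), P[3,5-(CF3)2C6H3]3 (20 mol%), 1,4-dioxane, 130 °C, sealed tube
Reagents that add atoms: none
Why: Oxidative addition of monovalent rhodium, made electron-poor by the fluorinated phosphine, into the strained acyl–Cα bond C7–C10 gives a rhodacyclopentanone; carbometalation of the tethered alkyne by the Rh–C10 bond (C10–C9) and acyl–vinyl reductive elimination (C7–C8) then deliver the cyclohexenone, a two-carbon expansion of the four-membered ring into ring B with simultaneous closure of ring C, driven by release of cyclobutanone strain. The closest known reaction type is the rhodium-catalysed intramolecular "cut-and-sew" of cyclobutanones with α-tethered alkynes, which gives cyclohexenone-fused five- and six-membered rings; here the 2,3-disubstituted furan serves as a rigid cis-alkene linker to reach the seven-membered ring. Ring C closes by 7-exo-dig migratory insertion across the alkyne, and ring B closes by reductive elimination from the seven-membered acyl–vinyl rhodacycle. No new stereocentre is created: C10 keeps its configuration (insertion with retention at the migrating carbon), C1, C4, C5 and C12 are untouched, and C9 becomes sp2. The step needs cleavage of C7–C10 and not C7–C6, and insertion faster than CO extrusion: both C–C insertions are reversible, but only the C10 rhodacycle has the alkyne within reach because the furan on C1 is cis to C7 on ring A, and the π-acidic phosphine disfavours decarbonylation.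

Step 15
Reactants: 22 tetracyclic enone
Product: 24 9-methyl ketone: C20 methyl α on quaternary C9 (cis to H10), C8–H carrying CH2OMe (C8 epimers, of no consequence), C7=O; rings A and C and lactone as in 22, via trimethylsilyl enol ether 23 (not isolated)
Conditions: Me2CuLi (from CuI and 2 MeLi), TMSCl, THF, −78 → −30 °C; aq. citric acid
Reagents that add atoms: lithium dimethylcuprate, [Li+].C[Cu-]C; chlorotrimethylsilane, C[Si](C)(C)Cl
Why: Chlorosilane-accelerated conjugate addition of the cuprate, trapped as the silyl enol ether so that methoxide is not lost while cuprate is present; methyl should add to the convex α face of C9, cis to H10, because the β face is covered by ring A (C1 and C4 flank it) and by ring C, and this sets the quaternary C9.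

Step 16
Reactants: 24 9-methyl ketone
Product: 25 8-methylene-7-ketone with conjugated butenolide (C3=C4–C18(=O)–O–C19H2); C20 α, H1, H10 and C19 α, C12 (R)-OTBS
Conditions: DBU, toluene, 40 °C
Reagents that add atoms: none
Why: E1cB loss of methanol from the β-methoxy ketone (only the C8 enolate can eliminate, C9 being quaternary) gives the exocyclic enone, and the same base moves the ring-A double bond into conjugation through the lactone dienolate (γ-protonation at C2), which removes the C4 stereocentre.

Step 17
Reactants: 25 8-methylene-7-ketone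
Product: 26 7β-alcohol (OH trans to the C20 methyl, H10 and C19), 8-methylene, 12-OTBS
Conditions: NaBH4, CeCl3·7H2O, MeOH, −78 °C
Reagents that add atoms: none
Why: Luche 1,2-reduction of the enone; in the all-cis tricycle the β face of C7 is flanked by the two ring carbons C4 (on C5) and C11 (on C9), so hydride should come from the α face and give the 7β-alcohol.

Step 18
Reactants: 26 7β-alcohol
Product: 27 7β-acetate, 12-OTBS
Conditions: Ac2O, pyridine, DMAP (cat.), CH2Cl2, 0 → 25 °C
Reagents that add atoms: acetic anhydride, CC(=O)OC(C)=O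
Why: DMAP-catalysed acylation of the secondary allylic alcohol with retention at C7.

Step 19
Reactants: 27 7β-acetate, 12-OTBS
Product: 28 7β-acetate, 12-alcohol
Conditions: HF·pyridine, pyridine, THF, 0 → 25 °C
Reagents that add atoms: none
Why: Buffered fluoride cleavage of the secondary silyl ether; the allylic acetate, butenolide and furan should be stable to these conditions.

Step 20
Reactants: 28 7β-acetate, 12-alcohol
Product: 29 target CNP0273675.2
Conditions: 1,1,1-triacetoxy-1,1-dihydro-1,2-benziodoxol-3(1H)-one, NaHCO3, CH2Cl2, 0 → 25 °C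
Reagents that add atoms: none
Why: Dess–Martin oxidation converts the furyl carbinol into the C12 ketone and erases the auxiliary stereocentre; no other oxidisable group is present.

## Compound list

1 | 3-bromofuran-2-carbaldehyde | O=Cc1occc1Br | starting material
2 | 2-(3-bromofuran-2-yl)-1,3-dioxolane | Brc1ccoc1C1OCCO1 | intermediate
3 | 2-(3-lithiofuran-2-yl)-1,3-dioxolane | [Li]c1ccoc1C1OCCO1 | intermediate
4 | 2-(1,3-dioxolan-2-yl)furan-3-carbaldehyde | O=Cc1ccoc1C1OCCO1 | intermediate
5 | allenylboronic acid pinacol ester | C=C=CB1OC(C)(C)C(C)(C)O1 | starting material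
6 | (R)-1-[2-(1,3-dioxolan-2-yl)furan-3-yl]but-3-yn-1-ol | C#CC[C@@H](O)c1ccoc1C1OCCO1 | intermediate
7 | TBS ether of 6 | C#CC[C@@H](O[Si](C)(C)C(C)(C)C)c1ccoc1C1OCCO1 | intermediate
8 | lithium acetylide of 7 | [Li]C#CC[C@@H](O[Si](C)(C)C(C)(C)C)c1ccoc1C1OCCO1 | intermediate
9 | (R)-tert-butyl{[1-(2-(1,3-dioxolan-2-yl)furan-3-yl)-5-methoxypent-3-yn-1-yl]oxy}dimethylsilane | COCC#CC[C@@H](O[Si](C)(C)C(C)(C)C)c1ccoc1C1OCCO1 | intermediate
10 | 3-[(R)-1-(tert-butyldimethylsilyloxy)-5-methoxypent-3-yn-1-yl]furan-2-carbaldehyde | COCC#CC[C@@H](O[Si](C)(C)C(C)(C)C)c1ccoc1C=O | intermediate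
11 | triethyl 4-phosphonocrotonate | CCOC(=O)/C=C/CP(=O)(OCC)OCC | starting material
12 | ethyl (2E,4E)-dienoate | CCOC(=O)/C=C/C=C/c1occc1[C@H](O[Si](C)(C)C(C)(C)C)CC#CCOC | intermediate
13 | (2E,4E)-dienoic acid | OC(=O)/C=C/C=C/c1occc1[C@H](O[Si](C)(C)C(C)(C)C)CC#CCOC | intermediate
14 | tert-butyldimethyl(prop-2-yn-1-yloxy)silane | C#CCO[Si](C)(C)C(C)(C)C | starting material
15 | trichloroacetyl chloride | ClC(Cl)(Cl)C(Cl)=O | starting material
16 | dichloroketene | ClC(Cl)=C=O | intermediate
17 | 3-[(tert-butyldimethylsilyloxy)methyl]-4,4-dichlorocyclobut-2-en-1-one | O=C1C=C(CO[Si](C)(C)C(C)(C)C)C1(Cl)Cl | intermediate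
18 | 3-[(tert-butyldimethylsilyloxy)methyl]cyclobut-2-en-1-one | O=C1C=C(CO[Si](C)(C)C(C)(C)C)C1 | intermediate
19 | 3-(hydroxymethyl)cyclobut-2-en-1-one | O=C1C=C(CO)C1 | intermediate
20 | cyclobutenone dienoate ester (Diels–Alder precursor) | O=C1C=C(COC(=O)/C=C/C=C/c2occc2[C@H](O[Si](C)(C)C(C)(C)C)CC#CCOC)C1 | intermediate
21 | Diels–Alder adduct (cis-fused cyclobutanone, trans-lactone, alkyne tether) | O=C1C[C@@]23COC(=O)[C@H]2C=C[C@H]([C@@H]13)c1occc1[C@H](O[Si](C)(C)C(C)(C)C)CC#CCOC | intermediate
22 | tetracyclic ring-B enone with 8-methoxymethyl group | COCC=1C(=O)C[C@@]23COC(=O)[C@H]2C=C[C@H]2c4occc4[C@H](O[Si](C)(C)C(C)(C)C)CC=1[C@H]23 | intermediate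
23 | trimethylsilyl enol ether (C7–OTMS, C7=C8) of the 9-methyl ketone | COCC1=C(O[Si](C)(C)C)C[C@@]23COC(=O)[C@H]2C=C[C@H]2c4occc4[C@H](O[Si](C)(C)C(C)(C)C)C[C@]1(C)[C@H]23 | intermediate
24 | 9α-methyl-8-(methoxymethyl) ketone, C8 epimers | COCC1C(=O)C[C@@]23COC(=O)[C@H]2C=C[C@H]2c4occc4[C@H](O[Si](C)(C)C(C)(C)C)C[C@]1(C)[C@H]23 | intermediate
25 | 8-methylene-7-ketone with conjugated butenolide, 12-OTBS | C=C1C(=O)C[C@@]23COC(=O)C2=CC[C@H]2c4occc4[C@H](O[Si](C)(C)C(C)(C)C)C[C@]1(C)[C@H]23 | intermediate
26 | 7β-alcohol, 12-OTBS | C=C1[C@@H](O)C[C@@]23COC(=O)C2=CC[C@H]2c4occc4[C@H](O[Si](C)(C)C(C)(C)C)C[C@]1(C)[C@H]23 | intermediate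
27 | 7β-acetate, 12-OTBS | C=C1[C@@H](OC(C)=O)C[C@@]23COC(=O)C2=CC[C@H]2c4occc4[C@H](O[Si](C)(C)C(C)(C)C)C[C@]1(C)[C@H]23 | intermediate
28 | 7β-acetate, 12-alcohol | C=C1[C@@H](OC(C)=O)C[C@@]23COC(=O)C2=CC[C@H]2c4occc4[C@H](O)C[C@]1(C)[C@H]23 | intermediate
29 | CNP0273675.2 | C=C1[C@@H](OC(C)=O)C[C@@]23COC(=O)C2=CC[C@H]2c4occc4C(=O)C[C@]1(C)[C@H]23 | target

## Step count and risks

Total step count: 20. Longest linear sequence: 17 (steps 1–8 and 12–20).

**Step 14 (key step).** The seven-membered alkyne insertion into the Rh–C10 bond may be too slow. Then CO extrusion from the rhodacycle, β-hydride loss next to C10, or migration of the ring-A double bond toward the furan could win.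

Fallback: a radical relay replaces the metal insertion; it sets out from 21 and comes back at 22. Condensation of 21 with NH2OH·HCl/pyridine should give the oxime F1, and acylation with 4-(trifluoromethyl)benzoyl chloride the O-acyl oxime F2. Single-electron reduction (Ir(ppy)3, i.e. tris(2-phenylpyridinato)iridium, blue light, diethyl 2,6-dimethyl-1,4-dihydropyridine-3,5-dicarboxylate as reductant) should generate the iminyl radical. β-Scission of the strained ring cleaves C7–C10 toward the secondary C10 radical, which closes ring C 7-exo-dig on the alkyne, cis to the C1 tether. The vinyl radical at C8 then closes ring B 6-exo on the nitrile carbon C7. Reduction gives the N–H ketimine F3, which hydrolyses on acidic work-up to 22.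

**Step 13.** The s-trans preference of the ester tether may slow the cycloaddition so that cyclobutenone decomposition competes, and facial or endo control may be incomplete.

Fallback: an intermolecular Diels–Alder reaction with an electron-rich diene, followed by oxidative lactonisation; it sets out from 12 and 18 and comes back at 21. DIBAL-H reduction of 12 should give the dienol F4, and TBSCl/imidazole its silyl ether F5. Cycloaddition of F5 with cyclobutenone 18 under the oxazaborolidinium catalyst of step 13 (furan-directed regiochemistry, ketone endo) should give the bis(silyloxymethyl) adduct F6. HF·pyridine removes the two primary silyl groups to give the diol F7. TEMPO/PhI(OAc)2 oxidises the less hindered C18 alcohol and closes the lactone onto the C19 alcohol, giving 21.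

**Step 15.** Conjugate addition to the fully substituted enone carbon may stall, premature loss of methoxide would allow a second methyl transfer, and attack on the β face would give the C9 epimer.

Fallback: a silicon-activated enone without C17, with C17 added afterwards by Peterson methylenation; it sets out from 7 and comes back at 25. n-BuLi then TMSCl should give the C-silyl alkyne F8, and acetal hydrolysis as in step 6 the aldehyde F9. Olefination with allyl (E)-4-(diethoxyphosphoryl)but-2-enoate gives the allyl dienoate F10, and Pd(PPh3)4/morpholine the acid F11. Esterification with 19 as in step 12 gives the triene F12; the conditions of steps 13 and 14 then give the adduct F13 and the 8-silyl enone F14. Lithium dimethylcuprate adds to F14 from the α face, and the α-silyl enolate is quenched with formaldehyde; Peterson elimination gives the 8-methylene ketone F15. DBU as in step 16 moves the ring-A double bond into conjugation and gives 25.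

## Further compounds

F1 | step 14 | oxime of 21 | ON=C1C[C@@]23COC(=O)[C@H]2C=C[C@H]([C@@H]13)c1occc1[C@H](O[Si](C)(C)C(C)(C)C)CC#CCOC
F2 | step 14 | O-[4-(trifluoromethyl)benzoyl] oxime of 21 | FC(F)(F)c1ccc(cc1)C(=O)ON=C1C[C@@]23COC(=O)[C@H]2C=C[C@H]([C@@H]13)c1occc1[C@H](O[Si](C)(C)C(C)(C)C)CC#CCOC
F3 | step 14 | N–H ketimine of 22 | COCC=1C(=N)C[C@@]23COC(=O)[C@H]2C=C[C@H]2c4occc4[C@H](O[Si](C)(C)C(C)(C)C)CC=1[C@H]23
F4 | step 13 | (2E,4E)-dienol from 12 | OC/C=C/C=C/c1occc1[C@H](O[Si](C)(C)C(C)(C)C)CC#CCOC
F5 | step 13 | TBS ether of F4 | CC(C)(C)[Si](C)(C)OC/C=C/C=C/c1occc1[C@H](O[Si](C)(C)C(C)(C)C)CC#CCOC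
F6 | step 13 | intermolecular cycloadduct with C18 and C19 silyloxymethyl groups | O=C1C[C@@]2(CO[Si](C)(C)C(C)(C)C)[C@@H](CO[Si](C)(C)C(C)(C)C)C=C[C@H]([C@@H]12)c1occc1[C@H](O[Si](C)(C)C(C)(C)C)CC#CCOC
F7 | step 13 | C18,C19-diol | O=C1C[C@@]2(CO)[C@@H](CO)C=C[C@H]([C@@H]12)c1occc1[C@H](O[Si](C)(C)C(C)(C)C)CC#CCOC
F8 | step 15 | C-trimethylsilyl alkyne from 7 | C[Si](C)(C)C#CC[C@@H](O[Si](C)(C)C(C)(C)C)c1ccoc1C1OCCO1
F9 | step 15 | silyl alkyne aldehyde | C[Si](C)(C)C#CC[C@@H](O[Si](C)(C)C(C)(C)C)c1ccoc1C=O
F10 | step 15 | allyl (2E,4E)-dienoate | C=CCOC(=O)/C=C/C=C/c1occc1[C@H](O[Si](C)(C)C(C)(C)C)CC#C[Si](C)(C)C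
F11 | step 15 | (2E,4E)-dienoic acid with silyl alkyne | OC(=O)/C=C/C=C/c1occc1[C@H](O[Si](C)(C)C(C)(C)C)CC#C[Si](C)(C)C
F12 | step 15 | cyclobutenone dienoate ester with silyl alkyne | O=C1C=C(COC(=O)/C=C/C=C/c2occc2[C@H](O[Si](C)(C)C(C)(C)C)CC#C[Si](C)(C)C)C1
F13 | step 15 | Diels–Alder adduct with silyl alkyne | O=C1C[C@@]23COC(=O)[C@H]2C=C[C@H]([C@@H]13)c1occc1[C@H](O[Si](C)(C)C(C)(C)C)CC#C[Si](C)(C)C
F14 | step 15 | 8-trimethylsilyl ring-B enone | C[Si](C)(C)C=1C(=O)C[C@@]23COC(=O)[C@H]2C=C[C@H]2c4occc4[C@H](O[Si](C)(C)C(C)(C)C)CC=1[C@H]23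
F15 | step 15 | 8-methylene-7-ketone with unconjugated lactone (C2=C3) | C=C1C(=O)C[C@@]23COC(=O)[C@H]2C=C[C@H]2c4occc4[C@H](O[Si](C)(C)C(C)(C)C)C[C@]1(C)[C@H]23
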